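**Retrosynthetic overview**
- Only the pyran C ring is built, and it is built last: the O1–C2 bond closes a 1-(B-aryl)-3-(A-aryl)propane-1,2-diol to the 2,3-trans flavan-3-ol.
- The diol comes from an α-hydroxy ketone by C=O reduction.
- Key C2–C3 disconnection between two carbonyl carbons: the catalyst-bound acyl anion of the B-ring aldehyde adds to the A-ring arylacetaldehyde (enantioselective cross-benzoin, sets C3).
- The A-ring aldehyde comes from 5-methoxyresorcinol bis-MOM ether by two directed ortho-lithiations (prenyl bromide, then ethylene oxide) and oxidation; the mirror symmetry of the prenylated arene fixes the regiochemistry.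

Assumption: 4-(methoxymethoxy)benzaldehyde is taken as a catalogue compound, and the triazolium precatalyst T of step 5 (from pyroglutamic acid) is used as whichever enantiomer gives Re-face attack on the acceptor aldehyde.

**Step 1**
Reactants: 1 5-methoxyresorcinol; 2 chloromethyl methyl ether
Product: 3 1-methoxy-3,5-bis(methoxymethoxy)benzene
Conditions: MOMCl (2.5 equiv), i-Pr2NEt (3 equiv), CH2Cl2, 0 °C → rt
Reagents that add atoms: chloromethyl methyl ether 2, COCCl
Why: Base-mediated O-alkylation (MOM acetal formation) of both phenols; the MOM ethers direct the two later lithiations and come off in the last step; no stereocenter.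

**Step 2**
Reactants: 3 1-methoxy-3,5-bis(methoxymethoxy)benzene; 4 prenyl bromide
Product: 6 5-methoxy-1,3-bis(methoxymethoxy)-2-(3-methylbut-2-en-1-yl)benzene, via aryllithium 5 (not isolated)
Conditions: n-BuLi (1.1 equiv), THF, 0 °C → rt; CuI (10 mol %), prenyl bromide, −78 °C → rt
Reagents that add atoms: prenyl bromide 4, CC(C)=CCBr
Why: Directed ortho-metalation takes the C–H flanked by the two OMOM groups (the most strongly coordinated and acidified site), and the aryllithium is allylated at the primary carbon of prenyl bromide (Cu-catalysed SN2); no stereocenter.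

**Step 3**
Reactants: 6 5-methoxy-1,3-bis(methoxymethoxy)-2-(3-methylbut-2-en-1-yl)benzene; 7 ethylene oxide
Product: 9 2-[6-methoxy-2,4-bis(methoxymethoxy)-3-(3-methylbut-2-en-1-yl)phenyl]ethan-1-ol, via aryllithium 8 (not isolated)
Conditions: n-BuLi (1.2 equiv), TMEDA, THF, 0 °C; ethylene oxide (3 equiv, THF solution), −78 °C → rt; H2O
Reagents that add atoms: ethylene oxide 7, C1CO1
Why: Second directed ortho-metalation at one of the two remaining ring C–H positions (equivalent by the mirror symmetry of 6, each between OMe and OMOM), followed by SN2 opening of the epoxide by the aryllithium; no stereocenter.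

**Step 4**
Reactants: 9 2-[6-methoxy-2,4-bis(methoxymethoxy)-3-(3-methylbut-2-en-1-yl)phenyl]ethan-1-ol
Product: 10 2-[6-methoxy-2,4-bis(methoxymethoxy)-3-(3-methylbut-2-en-1-yl)phenyl]acetaldehyde
Conditions: Dess–Martin periodinane (1.3 equiv), CH2Cl2, 0 °C → rt; used at once
Reagents that add atoms: none
Why: Dess–Martin oxidation of the primary alcohol stops at the aldehyde under near-neutral conditions that leave the MOM acetals and the prenyl alkene untouched; no stereocenter.

**Step 5 (key step)**
Reactants: 10 2-[6-methoxy-2,4-bis(methoxymethoxy)-3-(3-methylbut-2-en-1-yl)phenyl]acetaldehyde; 11 4-(methoxymethoxy)benzaldehyde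
Product: 12 (2S)-2-hydroxy-3-[6-methoxy-2,4-bis(methoxymethoxy)-3-(3-methylbut-2-en-1-yl)phenyl]-1-[4-(methoxymethoxy)phenyl]propan-1-one
Conditions: 11 (3 equiv), precatalyst T = 5-[hydroxy(diphenyl)methyl]-2-(pentafluorophenyl)-6,7-dihydro-5H-pyrrolo[2,1-c][1,2,4]triazol-2-ium tetrafluoroborate (15 mol %), i-Pr2NEt (15 mol %), 4 Å MS, THF, rt; 10 added over 8 h
Reagents that add atoms: none
Why: Proposed new method: an enantioselective intermolecular cross-benzoin in which the chiral triazolylidene adds to aromatic aldehyde 11 (held in threefold excess while 10 is fed slowly, so the catalyst-bound acyl anion, a Breslow-type enaminol, forms almost only from 11) and this reversed-polarity carbonyl carbon attacks the much more electrophilic aliphatic C=O of 10 on its Re face (acceptor held by the catalyst OH hydrogen bond, the other face screened by the CPh2 unit) to give the (S)-carbinol, while self-coupling of electron-rich 11 is slow and reversible and the conjugated aryl ketone 12 is not reopened; the closest known reaction types are the NHC-catalysed asymmetric benzoin condensation and chemoselective aromatic–aliphatic crossed acyloin reactions.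

**Step 6**
Reactants: 12 (2S)-2-hydroxy-3-[6-methoxy-2,4-bis(methoxymethoxy)-3-(3-methylbut-2-en-1-yl)phenyl]-1-[4-(methoxymethoxy)phenyl]propan-1-one
Product: 15 (2R,3S)-8-prenylafzelechin 5-methyl ether, via MOM-protected diol 13 (not isolated), via free pentaol 14 (not isolated)
Conditions: NaBH4 (1.5 equiv), MeOH–THF, 0 °C; then conc. HCl (to ca. 1.5 M), 45 °C; chromatography
Reagents that add atoms: none
Why: Borohydride reduction gives the diol (C1 epimer mixture, which does not matter), then acid-catalysed acetal exchange removes the three MOM groups and the p-hydroxybenzylic C1–OH ionises so that the ortho-phenol closes the pyran ring (SN1-type benzylic etherification, the established diol-to-flavan-3-ol closure) through a chair-like transition state with aryl and 3-OH both equatorial, giving mainly the 2,3-trans isomer (about 3:1 over cis expected, cis removed by chromatography) while C3 from step 5 is untouched.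

**Compound list**
1 | 5-methoxyresorcinol (5-methoxybenzene-1,3-diol) | COc1cc(O)cc(O)c1 | starting material
2 | chloromethyl methyl ether | COCCl | starting material
3 | 1-methoxy-3,5-bis(methoxymethoxy)benzene | COCOc1cc(OC)cc(OCOC)c1 | intermediate
4 | prenyl bromide (1-bromo-3-methylbut-2-ene) | CC(C)=CCBr | starting material
5 | [4-methoxy-2,6-bis(methoxymethoxy)phenyl]lithium | [Li]c1c(OCOC)cc(OC)cc1OCOC | intermediate (not isolated)
6 | 5-methoxy-1,3-bis(methoxymethoxy)-2-(3-methylbut-2-en-1-yl)benzene | COCOc1cc(OC)cc(OCOC)c1CC=C(C)C | intermediate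
7 | ethylene oxide | C1CO1 | starting material
8 | [6-methoxy-2,4-bis(methoxymethoxy)-3-(3-methylbut-2-en-1-yl)phenyl]lithium | [Li]c1c(OC)cc(OCOC)c(CC=C(C)C)c1OCOC | intermediate (not isolated)
9 | 2-[6-methoxy-2,4-bis(methoxymethoxy)-3-(3-methylbut-2-en-1-yl)phenyl]ethan-1-ol | OCCc1c(OC)cc(OCOC)c(CC=C(C)C)c1OCOC | intermediate
10 | 2-[6-methoxy-2,4-bis(methoxymethoxy)-3-(3-methylbut-2-en-1-yl)phenyl]acetaldehyde | O=CCc1c(OC)cc(OCOC)c(CC=C(C)C)c1OCOC | intermediate
11 | 4-(methoxymethoxy)benzaldehyde | COCOc1ccc(C=O)cc1 | starting material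
12 | (2S)-2-hydroxy-3-[6-methoxy-2,4-bis(methoxymethoxy)-3-(3-methylbut-2-en-1-yl)phenyl]-1-[4-(methoxymethoxy)phenyl]propan-1-one | COCOc1ccc(cc1)C(=O)[C@@H](O)Cc1c(OC)cc(OCOC)c(CC=C(C)C)c1OCOC | intermediate
13 | (1RS,2S)-3-[6-methoxy-2,4-bis(methoxymethoxy)-3-(3-methylbut-2-en-1-yl)phenyl]-1-[4-(methoxymethoxy)phenyl]propane-1,2-diol | COCOc1ccc(cc1)C(O)[C@@H](O)Cc1c(OC)cc(OCOC)c(CC=C(C)C)c1OCOC | intermediate (not isolated)
14 | (1RS,2S)-3-[2,4-dihydroxy-6-methoxy-3-(3-methylbut-2-en-1-yl)phenyl]-1-(4-hydroxyphenyl)propane-1,2-diol | Oc1ccc(cc1)C(O)[C@@H](O)Cc1c(OC)cc(O)c(CC=C(C)C)c1O | intermediate (not isolated)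
15 | 8-prenylafzelechin 5-methyl ether, (2R,3S)-2-(4-hydroxyphenyl)-5-methoxy-8-(3-methylbut-2-en-1-yl)-3,4-dihydro-2H-chromene-3,7-diol | COc1cc(O)c(CC=C(C)C)c2c1C[C@H](O)[C@@H](c1ccc(O)cc1)O2 | target

**Totals**
Total step count: 6. Longest linear sequence: 6 (1 → 3 → 6 → 9 → 10 → 12 → 15).

**Three steps most likely to fail**

Step 5 (cross-benzoin). The risks are self-acyloin of 10, the reversed cross product (10 as donor), and insufficient enantioselectivity. The fallback sets out from 11 (with 10) and comes back at 12. It makes the acyl donor unambiguous by using an acylsilane in a chiral metallophosphite-catalysed cross silyl benzoin. Aldehyde 11 is thioacetalised with propane-1,3-dithiol (cat. I2) to 2-[4-(methoxymethoxy)phenyl]-1,3-dithiane F1. F1 is lithiated (n-BuLi) and silylated with Et3SiCl to triethyl{2-[4-(methoxymethoxy)phenyl]-1,3-dithian-2-yl}silane F2, which is unmasked (I2, CaCO3, aqueous THF) to [4-(methoxymethoxy)phenyl](triethylsilyl)methanone F3. F3 and 10 with a catalytic TADDOL-derived lithium phosphite (the enantiomer giving the S adduct) react by phosphite addition, 1,2-Brook shift, addition to 10 and 1,4-silyl transfer. This gives (2S)-3-[6-methoxy-2,4-bis(methoxymethoxy)-3-(3-methylbut-2-en-1-yl)phenyl]-1-[4-(methoxymethoxy)phenyl]-2-(triethylsilyloxy)propan-1-one F4. Mild desilylation (AcOH/THF/H2O) returns 12.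

Step 6 (reduction, deprotection, ring closure). The risks are a modest trans:cis ratio in the ionising closure, a pinacol-type hydride shift of the benzylic cation, and acid damage to the ortho-prenylphenol. The fallback sets out from 10 and comes back at 15. It replaces the ionising closure by a stereospecific SN2 closure on a B ring that cannot ionise. 4-Formylphenyl methanesulfonate F5 (one step from 4-hydroxybenzaldehyde and MsCl) takes the place of 11 under the step 5 conditions and gives 4-{(2S)-2-hydroxy-3-[6-methoxy-2,4-bis(methoxymethoxy)-3-(3-methylbut-2-en-1-yl)phenyl]propanoyl}phenyl methanesulfonate F6. Catalyst-controlled transfer hydrogenation (RuCl[(R,R)-TsDPEN](p-cymene), HCO2H/Et3N, matched with the 2S centre) gives the syn diol 4-{(1S,2S)-1,2-dihydroxy-3-[6-methoxy-2,4-bis(methoxymethoxy)-3-(3-methylbut-2-en-1-yl)phenyl]propyl}phenyl methanesulfonate F7. Dilute HCl/MeOH removes the two MOM groups without ionising the mesyloxy-deactivated benzylic alcohol and gives 4-{(1S,2S)-3-[2,4-dihydroxy-6-methoxy-3-(3-methylbut-2-en-1-yl)phenyl]-1,2-dihydroxypropyl}phenyl methanesulfonate F8. Mitsunobu closure (PPh3, DIAD, THF, 0 °C) lets the ortho-phenol displace the benzylic oxygen with inversion and gives 4-[(2R,3S)-3,7-dihydroxy-5-methoxy-8-(3-methylbut-2-en-1-yl)-3,4-dihydro-2H-chromen-2-yl]phenyl methanesulfonate F9. Excess LDA (THF, −78 → 0 °C) cleaves the aryl mesylate to give 15.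

Step 3 (second lithiation). The risks are deprotonation of the benzylic/allylic prenyl CH2 instead of the ring, or incomplete ring lithiation. The fallback sets out from 6 and comes back at 8. It replaces C–H deprotonation by halogen–metal exchange. NBS (1.0 equiv, MeCN, −30 °C) brominates the only free, strongly activated ring position and gives 1-bromo-6-methoxy-2,4-bis(methoxymethoxy)-3-(3-methylbut-2-en-1-yl)benzene F10. t-BuLi (2.1 equiv, THF, −78 °C) exchanges bromine for lithium faster than any deprotonation and regenerates aryllithium 8, which is taken on with ethylene oxide to 9 as in step 3.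

**Further compounds**
F1 | step 5 | 2-[4-(methoxymethoxy)phenyl]-1,3-dithiane | COCOc1ccc(cc1)C1SCCCS1
F2 | step 5 | triethyl{2-[4-(methoxymethoxy)phenyl]-1,3-dithian-2-yl}silane | CC[Si](CC)(CC)C1(SCCCS1)c1ccc(OCOC)cc1
F3 | step 5 | [4-(methoxymethoxy)phenyl](triethylsilyl)methanone | CC[Si](CC)(CC)C(=O)c1ccc(OCOC)cc1
F4 | step 5 | (2S)-3-[6-methoxy-2,4-bis(methoxymethoxy)-3-(3-methylbut-2-en-1-yl)phenyl]-1-[4-(methoxymethoxy)phenyl]-2-(triethylsilyloxy)propan-1-one | COCOc1ccc(cc1)C(=O)[C@@H](O[Si](CC)(CC)CC)Cc1c(OC)cc(OCOC)c(CC=C(C)C)c1OCOC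
F5 | step 6 | 4-formylphenyl methanesulfonate | CS(=O)(=O)Oc1ccc(C=O)cc1
F6 | step 6 | 4-{(2S)-2-hydroxy-3-[6-methoxy-2,4-bis(methoxymethoxy)-3-(3-methylbut-2-en-1-yl)phenyl]propanoyl}phenyl methanesulfonate | CS(=O)(=O)Oc1ccc(cc1)C(=O)[C@@H](O)Cc1c(OC)cc(OCOC)c(CC=C(C)C)c1OCOC
F7 | step 6 | 4-{(1S,2S)-1,2-dihydroxy-3-[6-methoxy-2,4-bis(methoxymethoxy)-3-(3-methylbut-2-en-1-yl)phenyl]propyl}phenyl methanesulfonate | CS(=O)(=O)Oc1ccc(cc1)[C@H](O)[C@@H](O)Cc1c(OC)cc(OCOC)c(CC=C(C)C)c1OCOC
F8 | step 6 | 4-{(1S,2S)-3-[2,4-dihydroxy-6-methoxy-3-(3-methylbut-2-en-1-yl)phenyl]-1,2-dihydroxypropyl}phenyl methanesulfonate | CS(=O)(=O)Oc1ccc(cc1)[C@H](O)[C@@H](O)Cc1c(OC)cc(O)c(CC=C(C)C)c1O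
F9 | step 6 | 4-[(2R,3S)-3,7-dihydroxy-5-methoxy-8-(3-methylbut-2-en-1-yl)-3,4-dihydro-2H-chromen-2-yl]phenyl methanesulfonate | COc1cc(O)c(CC=C(C)C)c2c1C[C@H](O)[C@@H](c1ccc(OS(C)(=O)=O)cc1)O2
F10 | step 3 | 1-bromo-6-methoxy-2,4-bis(methoxymethoxy)-3-(3-methylbut-2-en-1-yl)benzene | Brc1c(OC)cc(OCOC)c(CC=C(C)C)c1OCOC
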